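**Plan**
1. Retrosynthetic cuts: the enone at Cα=Cβ (aldol condensation with masked 4-hydroxybenzaldehyde), the aryl ketone at C6–C(=O) (Fries transfer of an O-acetyl group), the dihydropyran at O1–C2 (phenol opening of a prenyl epoxide), and ring A at C8a–C4a, C5–C6 and C8–C8a (cyclobutenone/siloxyalkyne benzannulation).
2. Enabling feature: ring A is a phloroglucinol whose three oxygens differ (C5 OH, C7 OMe, C8a ring ether) and whose C4a carbon substituent lies between two of them; a methoxy vinylketene and a prenyl ynol silyl ether deliver this as OMe, O-silyl and free OH.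
3. Forward order: ring A first (steps 1–5), the pyran ring second by closure of the one free phenol onto the epoxide (steps 6–8), then C6 acetylation and attachment of the cinnamoyl arm (steps 9–13).
4. Stereochemistry: the only stereocentre, C3 (R), comes from a Shi epoxidation with the D-fructose-derived ketone; the epoxide is opened at its tertiary carbon, so the C3–O bond is never broken. The enone is E by thermodynamic control.

Key step: step 5

Remark: ethyl 4-methylpent-3-enoate (7) is treated as a catalogue ester; if unavailable, Fischer esterification of 4-methylpent-3-enoic acid supplies it.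

**Step 1**
Reactants: 1 ethoxyethyne (ethoxyacetylene); 2 acetyl chloride
Product: 4 3-ethoxycyclobut-2-en-1-one, via ketene 3 (not isolated)
Conditions: Et3N, CH2Cl2, 0 °C → rt (2 added slowly, 1 in excess)
Reagents that add atoms: none
Why: Dehydrochlorination of the acid chloride releases ketene, which undergoes thermal [2+2] cycloaddition with the electron-rich alkyne (ketene carbonyl carbon to the unsubstituted alkyne carbon), the established entry to 3-alkoxycyclobutenones.

**Step 2**
Reactants: 4 3-ethoxycyclobut-2-en-1-one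
Product: 5 cyclobutane-1,3-dione
Conditions: H2SO4 (ca. 90%), −10 → 0 °C; then ice–H2O, Et2O extraction
Reagents that add atoms: water, O
Why: Acid-catalysed hydrolysis of the vinylogous ester (water adds at C3, ethanol leaves) should give the strongly acidic 1,3-dione without opening the four-membered ring.

**Step 3**
Reactants: 5 cyclobutane-1,3-dione
Product: 6 3-methoxycyclobut-2-en-1-one
Conditions: Me3SiCHN2, MeOH–Et2O, 0 °C
Reagents that add atoms: trimethylsilyldiazomethane, C[Si](C)(C)C=[N+]=[N-]
Why: The dione behaves as a vinylogous carboxylic acid and should be O-methylated by the diazoalkane as in an esterification, giving the methyl enol ether.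

**Step 4**
Reactants: 7 ethyl 4-methylpent-3-enoate
Product: 10 triisopropyl[(5-methylhex-4-en-1-yn-1-yl)oxy]silane, via dibromo enolate 8 (not isolated), via lithium ynolate 9 (not isolated)
Conditions: CH2Br2, LiTMP (lithium 2,2,6,6-tetramethylpiperidide), THF, −78 °C; LiN(SiMe3)2; n-BuLi, −78 °C → rt; iPr3SiCl, −78 °C → rt
Reagents that add atoms: dibromomethane, BrCBr; triisopropylsilyl chloride, CC(C)[Si](Cl)(C(C)C)C(C)C
Why: Kowalski ester homologation: dibromomethyllithium adds to the ester, the dibromo ketone enolate undergoes bromine–lithium exchange and 1,2-shift to the ynolate, and the bulky silyl chloride traps it on oxygen.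

**Step 5**
Reactants: 6 3-methoxycyclobut-2-en-1-one; 10 triisopropyl[(5-methylhex-4-en-1-yn-1-yl)oxy]silane
Product: 15 5-methoxy-2-(3-methylbut-2-en-1-yl)-3-[(triisopropylsilyl)oxy]phenol, via vinylketene 11 (not isolated), via vinylcyclobutenone 12 (not isolated), via dienylketene 13 (not isolated), via cyclohexadienone 14 (not isolated)
Conditions: PhMe, 80 °C then 110 °C, sealed tube (10 in slight excess)
Reagents that add atoms: none
Why: Heating opens 6 by four-electron electrocyclic cleavage to methoxy vinylketene 11, whose ketene C=C adds [2+2] to the siloxyalkyne to give 4-vinylcyclobutenone 12; a second four-electron opening gives dienylketene 13, six-electron electrocyclisation gives dienone 14, and enolisation gives phenol 15. This is the Danheiser benzannulation in its siloxyalkyne form, documented for 3-alkylcyclobutenones giving 2-substituted resorcinol monosilyl ethers; the 3-alkoxy partner differs only in carrying a donor in place of alkyl. The one ring formed, benzene ring A, is closed by the disrotatory 6π electrocyclisation that makes C8–C8a, after C8a–C4a and C5–C6 have been made in the ketene [2+2] step. No stereocentre is created. The step needs regiocontrol in the [2+2] addition and preference for the alkyne over the prenyl olefin: oxygen makes the prenyl-bearing alkyne carbon the nucleophilic terminus, so it bonds to the ketene carbonyl carbon and places prenyl ortho and silyloxy meta to the new hydroxyl, while the unactivated trisubstituted olefin is far less reactive toward the ketene.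

**Step 6**
Reactants: 15 5-methoxy-2-(3-methylbut-2-en-1-yl)-3-[(triisopropylsilyl)oxy]phenol
Product: 16 [3-(benzyloxy)-5-methoxy-2-(3-methylbut-2-en-1-yl)phenoxy]triisopropylsilane
Conditions: BnBr, K2CO3, DMF, rt
Reagents that add atoms: benzyl bromide, BrCc1ccccc1
Why: Williamson etherification of the only free phenol masks it so that no phenoxide can open the epoxide in the basic epoxidation medium, and the benzyl group can later be removed by neutral hydrogenolysis; the hindered aryl silyl ether should tolerate K2CO3.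

**Step 7**
Reactants: 16 [3-(benzyloxy)-5-methoxy-2-(3-methylbut-2-en-1-yl)phenoxy]triisopropylsilane
Product: 17 {3-(benzyloxy)-2-{[(2R)-3,3-dimethyloxiran-2-yl]methyl}-5-methoxyphenoxy}triisopropylsilane
Conditions: D-fructose-derived Shi ketone (0.3 equiv), Oxone (2KHSO5·KHSO4·K2SO4), K2CO3, Bu4NHSO4, MeCN–CH2(OMe)2, aq. Na2B4O7/Na2EDTA buffer (pH ca. 10.5), 0 °C
Reagents that add atoms: potassium peroxymonosulfate (as Oxone), [K+].[O-]S(=O)(=O)OO
Why: Shi asymmetric epoxidation: the chiral dioxirane from the ketone and KHSO5 transfers oxygen through a spiro transition state to the face of the R–CH2–CH=CMe2 olefin that gives the (R)-epoxide, so the catalyst sets the stereocentre.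

**Step 8**
Reactants: 17 {3-(benzyloxy)-2-{[(2R)-3,3-dimethyloxiran-2-yl]methyl}-5-methoxyphenoxy}triisopropylsilane
Product: 19 (3R)-7-methoxy-2,2-dimethyl-5-[(triisopropylsilyl)oxy]-3,4-dihydro-2H-chromen-3-ol, via epoxy phenol 18 (not isolated)
Conditions: H2 (1 atm), 10% Pd/C, EtOAc, rt; filter; CSA (0.1 equiv), CH2Cl2, −20 → 0 °C
Reagents that add atoms: none
Why: Hydrogenolysis frees the phenol under neutral conditions, and Brønsted acid then promotes 6-endo (Markovnikov) epoxide opening at the tertiary carbon, so the pyran closes on the one free phenol and the C3–O bond keeps its (R) configuration.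

**Step 9**
Reactants: 19 (3R)-7-methoxy-2,2-dimethyl-5-[(triisopropylsilyl)oxy]-3,4-dihydro-2H-chromen-3-ol
Product: 21 (3R)-7-methoxy-2,2-dimethyl-3,4-dihydro-2H-chromene-3,5-diyl diacetate, via chromanediol 20 (not isolated)
Conditions: Bu4NF, THF, 0 °C; then Ac2O (excess), Et3N, DMAP, 0 °C → rt
Reagents that add atoms: acetic anhydride, CC(=O)OC(C)=O
Why: Fluoride cleaves the aryl silyl ether, and DMAP-catalysed acetylation of the phenoxide and the secondary alcohol in the same flask gives the Fries substrate with the C3 hydroxyl protected.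

**Step 10**
Reactants: 21 (3R)-7-methoxy-2,2-dimethyl-3,4-dihydro-2H-chromene-3,5-diyl diacetate
Product: 22 (3R)-6-acetyl-5-hydroxy-7-methoxy-2,2-dimethyl-3,4-dihydro-2H-chromen-3-yl acetate
Conditions: BF3·OEt2 (3 equiv), ClCH2CH2Cl, 70 °C; aq. work-up
Reagents that add atoms: none
Why: Fries rearrangement: BF3 moves the acyl group of the aryl acetate to C6, the only free position ortho to the C5 oxygen, where the ketone is held as a difluoroboron chelate that a C8 ketone could not form; the alkyl acetate does not migrate.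

**Step 11**
Reactants: 23 4-hydroxybenzaldehyde
Product: 24 4-(methoxymethoxy)benzaldehyde
Conditions: MOMCl, iPr2NEt, CH2Cl2, 0 °C → rt
Reagents that add atoms: chloromethyl methyl ether, COCCl
Why: O-alkylation of the phenol gives a base-stable acetal, so the aldehyde is not deactivated as a phenoxide during the condensation.

**Step 12**
Reactants: 22 (3R)-6-acetyl-5-hydroxy-7-methoxy-2,2-dimethyl-3,4-dihydro-2H-chromen-3-yl acetate; 24 4-(methoxymethoxy)benzaldehyde
Product: 26 (2E)-1-[(3R)-3,5-dihydroxy-7-methoxy-2,2-dimethyl-3,4-dihydro-2H-chromen-6-yl]-3-[4-(methoxymethoxy)phenyl]prop-2-en-1-one, via hydroxy ketone 25 (not isolated)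
Conditions: KOH (50% aq., excess), EtOH, rt; cold dilute HCl to pH ca. 5
Reagents that add atoms: none
Why: Claisen–Schmidt condensation: hydroxide saponifies the C3 acetate, the methyl ketone enolate adds to the non-enolisable aldehyde, and E1cB loss of water gives the conjugated (E)-enone, the thermodynamically favoured geometry.

**Step 13**
Reactants: 26 (2E)-1-[(3R)-3,5-dihydroxy-7-methoxy-2,2-dimethyl-3,4-dihydro-2H-chromen-6-yl]-3-[4-(methoxymethoxy)phenyl]prop-2-en-1-one
Product: 27 (2E)-1-[(3R)-3,5-dihydroxy-7-methoxy-2,2-dimethyl-3,4-dihydro-2H-chromen-6-yl]-3-(4-hydroxyphenyl)prop-2-en-1-one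
Conditions: 3 M HCl (aq.), MeOH, rt → 40 °C
Reagents that add atoms: none
Why: Acid-catalysed acetal methanolysis (methoxymethyl ether cleavage) should free the phenol, while the chroman ether, the secondary alcohol and the hydrogen-bonded 2'-hydroxychalcone tolerate dilute acid at moderate temperature.

**Compound list**
1 | ethoxyethyne (ethoxyacetylene) | CCOC#C | starting material
2 | acetyl chloride | CC(Cl)=O | starting material
3 | ketene (ethenone) | C=C=O | intermediate
4 | 3-ethoxycyclobut-2-en-1-one | CCOC1=CC(=O)C1 | intermediate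
5 | cyclobutane-1,3-dione | O=C1CC(=O)C1 | intermediate
6 | 3-methoxycyclobut-2-en-1-one | COC1=CC(=O)C1 | intermediate
7 | ethyl 4-methylpent-3-enoate | CCOC(=O)CC=C(C)C | starting material
8 | lithium 1,1-dibromo-5-methylhexa-1,4-dien-2-olate | [Li]OC(CC=C(C)C)=C(Br)Br | intermediate
9 | lithium 5-methylhex-4-en-1-yn-1-olate | [Li]OC#CCC=C(C)C | intermediate
10 | triisopropyl[(5-methylhex-4-en-1-yn-1-yl)oxy]silane | CC(C)=CCC#CO[Si](C(C)C)(C(C)C)C(C)C | intermediate
11 | 3-methoxybuta-1,3-dien-1-one | COC(=C)C=C=O | intermediate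
12 | 4-(1-methoxyethenyl)-2-(3-methylbut-2-en-1-yl)-3-[(triisopropylsilyl)oxy]cyclobut-2-en-1-one (racemic at C4) | COC(=C)C1C(=O)C(CC=C(C)C)=C1O[Si](C(C)C)(C(C)C)C(C)C | intermediate
13 | (3E)-5-methoxy-2-(3-methylbut-2-en-1-yl)-3-[(triisopropylsilyl)oxy]hexa-1,3,5-trien-1-one | COC(=C)/C=C(O[Si](C(C)C)(C(C)C)C(C)C)\C(CC=C(C)C)=C=O | intermediate
14 | 5-methoxy-2-(3-methylbut-2-en-1-yl)-3-[(triisopropylsilyl)oxy]cyclohexa-2,4-dien-1-one | COC1=CC(O[Si](C(C)C)(C(C)C)C(C)C)=C(CC=C(C)C)C(=O)C1 | intermediate
15 | 5-methoxy-2-(3-methylbut-2-en-1-yl)-3-[(triisopropylsilyl)oxy]phenol | COc1cc(O)c(CC=C(C)C)c(O[Si](C(C)C)(C(C)C)C(C)C)c1 | intermediate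
16 | [3-(benzyloxy)-5-methoxy-2-(3-methylbut-2-en-1-yl)phenoxy]triisopropylsilane | COc1cc(OCc2ccccc2)c(CC=C(C)C)c(O[Si](C(C)C)(C(C)C)C(C)C)c1 | intermediate
17 | {3-(benzyloxy)-2-{[(2R)-3,3-dimethyloxiran-2-yl]methyl}-5-methoxyphenoxy}triisopropylsilane | COc1cc(OCc2ccccc2)c(C[C@H]2OC2(C)C)c(O[Si](C(C)C)(C(C)C)C(C)C)c1 | intermediate
18 | 2-{[(2R)-3,3-dimethyloxiran-2-yl]methyl}-5-methoxy-3-[(triisopropylsilyl)oxy]phenol | COc1cc(O)c(C[C@H]2OC2(C)C)c(O[Si](C(C)C)(C(C)C)C(C)C)c1 | intermediate
19 | (3R)-7-methoxy-2,2-dimethyl-5-[(triisopropylsilyl)oxy]-3,4-dihydro-2H-chromen-3-ol | COc1cc2c(c(O[Si](C(C)C)(C(C)C)C(C)C)c1)C[C@@H](O)C(C)(C)O2 | intermediate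
20 | (3R)-7-methoxy-2,2-dimethyl-3,4-dihydro-2H-chromene-3,5-diol | COc1cc2c(c(O)c1)C[C@@H](O)C(C)(C)O2 | intermediate
21 | (3R)-7-methoxy-2,2-dimethyl-3,4-dihydro-2H-chromene-3,5-diyl diacetate | COc1cc2c(c(OC(C)=O)c1)C[C@@H](OC(C)=O)C(C)(C)O2 | intermediate
22 | (3R)-6-acetyl-5-hydroxy-7-methoxy-2,2-dimethyl-3,4-dihydro-2H-chromen-3-yl acetate | COc1cc2c(c(O)c1C(C)=O)C[C@@H](OC(C)=O)C(C)(C)O2 | intermediate
23 | 4-hydroxybenzaldehyde | O=Cc1ccc(O)cc1 | starting material
24 | 4-(methoxymethoxy)benzaldehyde | COCOc1ccc(C=O)cc1 | intermediate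
25 | 1-[(3R)-3,5-dihydroxy-7-methoxy-2,2-dimethyl-3,4-dihydro-2H-chromen-6-yl]ethan-1-one | COc1cc2c(c(O)c1C(C)=O)C[C@@H](O)C(C)(C)O2 | intermediate
26 | (2E)-1-[(3R)-3,5-dihydroxy-7-methoxy-2,2-dimethyl-3,4-dihydro-2H-chromen-6-yl]-3-[4-(methoxymethoxy)phenyl]prop-2-en-1-one | COc1cc2c(c(O)c1C(=O)/C=C/c1ccc(OCOC)cc1)C[C@@H](O)C(C)(C)O2 | intermediate
27 | (2E)-1-[(3R)-3,5-dihydroxy-7-methoxy-2,2-dimethyl-3,4-dihydro-2H-chromen-6-yl]-3-(4-hydroxyphenyl)prop-2-en-1-one | COc1cc2c(c(O)c1C(=O)/C=C/c1ccc(O)cc1)C[C@@H](O)C(C)(C)O2 | target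

**Step count and risks**
Total: 13 steps. Longest linear sequence: 11 steps (1, 2, 3, 5, 6, 7, 8, 9, 10, 12, 13).

Most likely to fail, in order:

Step 5. The donor-substituted cyclobutenone may not open to the vinylketene at a temperature the siloxyalkyne survives, or the vinylketene may be lost to dimerisation or to acylation of the product phenol before the alkyne traps it. The fallback sets out from siloxyalkyne 10 and comes back at phenol 15, generating the same vinylketene photochemically at room temperature. Commercial 3,3-dimethoxybutan-2-one would lose methanol (cat. TsOH, distillation) to give 3-methoxybut-3-en-2-one F1. Its lithium enolate (LiN(SiMe3)2, THF, −78 °C) would be trifluoroacetylated with CF3CO2CH2CF3 to 1,1,1-trifluoro-5-methoxyhex-5-ene-2,4-dione F2. Detrifluoroacetylative diazo transfer (MsN3, Et3N, H2O, MeCN) would then give 1-diazo-3-methoxybut-3-en-2-one F3. Irradiation of F3 with 10 (CH2Cl2, Pyrex-filtered Hg lamp) should trigger a Wolff rearrangement to vinylketene 11, after which the sequence 12 → 13 → 14 → 15 proceeds as before, completed by brief warming in toluene.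

Step 8. The phenol may attack the secondary epoxide carbon (5-exo closure to a dihydrobenzofuran carbinol) in competition with the 6-endo path, or cyclise unselectively during hydrogenolysis. The fallback sets out from phenol 15 and comes back at chromanol 19, closing the heterocycle before oxygen is introduced. DDQ (benzene, reflux) would effect oxidative cyclisation of the o-prenylphenol to triisopropyl[(7-methoxy-2,2-dimethyl-2H-chromen-5-yl)oxy]silane F4. Jacobsen epoxidation with the (R,R)-(salen)MnCl catalyst (NaOCl, 4-phenylpyridine N-oxide, CH2Cl2, 0 °C) is expected, by analogy with other 2,2-dimethylchromenes, to give (3R,4R)-3,4-epoxy-7-methoxy-2,2-dimethyl-5-[(triisopropylsilyl)oxy]chromane F5. LiAlH4 (THF, 0 °C) would then deliver hydride to the benzylic C4 and leave the C3–O bond in place. This is the reserve and not the first choice because the epoxide of so electron-rich a chromene is labile and would have to be reduced without purification.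

Step 10. The acyl group may be delivered to C8 (para to the C5 oxygen) instead of C6, or the Lewis acid may cleave the tertiary chroman ether. The fallback sets out from chromanediol 20 (isolated after the fluoride treatment of step 9) and comes back at hydroxy ketone 25, replacing electrophilic acylation by directed ortho-metalation. MOMCl/iPr2NEt (CH2Cl2, reflux) would give (3R)-7-methoxy-3,5-bis(methoxymethoxy)-2,2-dimethylchromane F6. Lithiation with n-BuLi/TMEDA (THF, 0 °C) should occur at C6, between the aryl acetal oxygen and the methoxy group, and quenching with N-methoxy-N-methylacetamide would give 1-[(3R)-7-methoxy-3,5-bis(methoxymethoxy)-2,2-dimethyl-3,4-dihydro-2H-chromen-6-yl]ethan-1-one F7. HCl in MeOH would remove both acetals to give 25, which then enters the condensation of step 12 under the same conditions.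

**Further compounds**
F1 | step 5 | 3-methoxybut-3-en-2-one | COC(=C)C(C)=O
F2 | step 5 | 1,1,1-trifluoro-5-methoxyhex-5-ene-2,4-dione | COC(=C)C(=O)CC(=O)C(F)(F)F
F3 | step 5 | 1-diazo-3-methoxybut-3-en-2-one | COC(=C)C(=O)C=[N+]=[N-]
F4 | step 8 | triisopropyl[(7-methoxy-2,2-dimethyl-2H-chromen-5-yl)oxy]silane | COc1cc2c(C=CC(C)(C)O2)c(O[Si](C(C)C)(C(C)C)C(C)C)c1
F5 | step 8 | (3R,4R)-3,4-epoxy-7-methoxy-2,2-dimethyl-5-[(triisopropylsilyl)oxy]chromane | COc1cc2c(c(O[Si](C(C)C)(C(C)C)C(C)C)c1)[C@H]1O[C@H]1C(C)(C)O2
F6 | step 10 | (3R)-7-methoxy-3,5-bis(methoxymethoxy)-2,2-dimethylchromane | COc1cc2c(c(OCOC)c1)C[C@@H](OCOC)C(C)(C)O2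
F7 | step 10 | 1-[(3R)-7-methoxy-3,5-bis(methoxymethoxy)-2,2-dimethyl-3,4-dihydro-2H-chromen-6-yl]ethan-1-one | COc1cc2c(c(OCOC)c1C(C)=O)C[C@@H](OCOC)C(C)(C)O2
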